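Retrosynthetic overview
1. Target ⇐ tris-silyl Z-macrolide (one fluoride step) ⇐ ring ynoate (syn semihydrogenation gives the Z-C2=C3 bond) ⇐ its cobalt complex (cobalt taken off).
2. Key disconnection: C12–C13, the middle bond of the (CH2)12 tether. The saturated ring complex comes from an open-chain diene complex by ring-closing metathesis and diimide saturation in one flask, so the ring, the tether and its final oxidation level arrive together.
3. Enabling feature: C2 and C3 are carried as an alkyne bound in a C2Co2 tetrahedrane (Co2(CO)6 complex, a temporary ring). It bends C1–C2–C3–C4 to about 140°, as the later Z-alkene does, and hides the only competing π bond. The two vinyl groups at the ends of the (CH2)5 arms on C6 and C19 are then the sole reactive sites.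
4. The diene complex comes from a C13–C24 propiolate and a C4–C12 epoxy aldehyde (C3–C4 bond). Both C4 epimers are funnelled through one ynone into the (4R)-alcohol by a reagent-controlled Midland reduction.
5. The propiolate comes from methyl (R)-3-hydroxybutanoate (C23), a syn-reduction (C21) and a Ti–TADDOLate alkylzinc addition (C19). The aldehyde comes from a Sharpless epoxidation (C5, C6). Both arms come from 7-bromohept-1-ene. Ring order: oxirane (step 9), C2Co2 tetrahedrane (step 15), 20-membered lactone (step 16).

Key step: step 16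

Remark on the chemistry: positions are numbered from the lactone carbonyl (C1) to the methyl group (C24). The SMILES is read as 2Z, 4R, trans-oxirane 5S,6S (threo to C4), and all-syn 19S,21R,23R. TBS = tert-butyldimethylsilyl. CIP letters of some centres change with the silyl groups while the spatial arrangement stays the same.

Step 1
Reactants: 1 methyl (R)-3-hydroxybutanoate; 2 tert-butyl acetate
Product: 4 tert-butyl (5R)-5-hydroxy-3-oxohexanoate, via lithium tert-butyl acetate enolate 3 (not isolated)
Conditions: 2, LiN(iPr)2 (3.5 equiv each), THF, −78 °C; 1, −78 to −20 °C; AcOH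
Reagents that add atoms: lithium diisopropylamide CC(C)N([Li])C(C)C (its lithium stays only in 3)
Why: Crossed Claisen condensation in which excess enolate 3 first deprotonates the hydroxyl group and then acylates at the methyl ester, while the C23 stereocentre comes unchanged from the chiral pool.

Step 2
Reactants: 4 tert-butyl (5R)-5-hydroxy-3-oxohexanoate
Product: 5 tert-butyl (3R,5R)-3,5-dihydroxyhexanoate
Conditions: Et2BOMe, THF/MeOH (4:1), −78 °C; NaBH4; MeOH co-evaporation
Reagents that add atoms: none
Why: Narasaka–Prasad reduction, in which Et2BOMe ties the C23 hydroxyl and the C21 ketone into a six-membered boron chelate that external hydride attacks axially, setting C21 1,3-syn to C23.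

Step 3
Reactants: 5 tert-butyl (3R,5R)-3,5-dihydroxyhexanoate
Product: 6 tert-butyl (3R,5R)-3,5-bis(tert-butyldimethylsilyloxy)hexanoate
Conditions: TBSCl, imidazole, DMF, rt
Reagents that add atoms: tert-butyldimethylsilyl chloride CC(C)(C)[Si](C)(C)Cl
Why: Standard silylation of both secondary alcohols, chosen so that a single fluoride step at the end frees all hydroxyl groups.

Step 4
Reactants: 6 tert-butyl (3R,5R)-3,5-bis(tert-butyldimethylsilyloxy)hexanoate
Product: 7 (3R,5R)-3,5-bis(tert-butyldimethylsilyloxy)hexanal
Conditions: iBu2AlH (1.1 equiv), toluene, −78 °C; MeOH, aq. KNaC4H4O6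
Reagents that add atoms: none
Why: Partial ester reduction, in which the aluminium hemiacetal of the hindered tert-butyl ester is stable at −78 °C and collapses to the aldehyde only on work-up.

Step 5
Reactants: 7 (3R,5R)-3,5-bis(tert-butyldimethylsilyloxy)hexanal; 8 7-bromohept-1-ene
Product: 11 (2R,4S,6S)-2,4-bis(tert-butyldimethylsilyloxy)tridec-12-en-6-ol, via hept-6-enylmagnesium bromide 9 (not isolated), via di(hept-6-enyl)zinc 10 (not isolated)
Conditions: 8, Mg, Et2O, reflux; ZnCl2 (0.5 equiv per 9), Et2O, then 1,4-dioxane, filtration; (4R,5R)-TADDOL (20 mol %), Ti(OiPr)4 (1.4 equiv), toluene, −25 °C, then 7; H2O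
Reagents that add atoms: magnesium [Mg] (stays only in 9); zinc chloride Cl[Zn]Cl (its zinc stays only in 10)
Why: Ti–TADDOLate-catalysed asymmetric dialkylzinc addition, in which the (R,R)-TADDOLate directs the alkyl group to the Si face of aliphatic aldehydes under reagent control, setting C19 as S and completing the all-syn C19/C21/C23 array.

Step 6
Reactants: 11 (2R,4S,6S)-2,4-bis(tert-butyldimethylsilyloxy)tridec-12-en-6-ol; 12 propiolic acid
Product: 13 (2R,4S,6S)-2,4-bis(tert-butyldimethylsilyloxy)tridec-12-en-6-yl prop-2-ynoate
Conditions: DCC, DMAP (cat.), CH2Cl2, −20 to 0 °C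
Reagents that add atoms: none
Why: Steglich esterification at low temperature acylates the C19 hydroxyl with retention and avoids conjugate addition to the propiolate.

Step 7
Reactants: 8 7-bromohept-1-ene; 14 prop-2-yn-1-ol
Product: 16 dec-9-en-2-yn-1-ol, via dilithiated prop-2-yn-1-ol 15 (not isolated)
Conditions: 14, n-BuLi (2.1 equiv), THF/DMPU, −78 to 0 °C; 8, rt; H2O
Reagents that add atoms: n-butyllithium [Li]CCCC (its lithium stays only in 15)
Why: C-alkylation of the propargyl alcohol dianion, in which the alkoxide stays unreactive and the acetylide displaces the primary bromide by SN2.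

Step 8
Reactants: 16 dec-9-en-2-yn-1-ol
Product: 17 (2E)-deca-2,9-dien-1-ol
Conditions: LiAlH4, THF, reflux; H2O
Reagents that add atoms: none
Why: Hydroxyl-directed trans-hydroalumination of the propargylic alcohol followed by protonolysis gives the E-allylic alcohol and leaves the remote vinyl group alone.

Step 9
Reactants: 17 (2E)-deca-2,9-dien-1-ol
Product: 18 [(2S,3S)-3-(hept-6-en-1-yl)oxiran-2-yl]methanol
Conditions: Ti(OiPr)4 (10 mol %), L-(+)-diethyl tartrate (12 mol %), t-BuOOH, 4 Å molecular sieves, CH2Cl2, −20 °C
Reagents that add atoms: tert-butyl hydroperoxide CC(C)(C)OO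
Why: Sharpless asymmetric epoxidation, in which L-(+)-diethyl tartrate delivers oxygen to the titanium-bound E-allylic alcohol on the face that gives the (2S,3S)-epoxide, setting C5 and C6, while the unbound terminal alkene does not react.

Step 10
Reactants: 18 [(2S,3S)-3-(hept-6-en-1-yl)oxiran-2-yl]methanol
Product: 19 (2R,3S)-3-(hept-6-en-1-yl)oxirane-2-carbaldehyde
Conditions: Dess–Martin periodinane, CH2Cl2, 0 °C to rt
Reagents that add atoms: none
Why: Dess–Martin oxidation is mild enough to give the epoxy aldehyde without epimerisation at C5 or opening of the oxirane.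

Step 11
Reactants: 13 (2R,4S,6S)-2,4-bis(tert-butyldimethylsilyloxy)tridec-12-en-6-yl prop-2-ynoate; 19 (2R,3S)-3-(hept-6-en-1-yl)oxirane-2-carbaldehyde
Product: 21 open-chain 4-hydroxy-2-ynoate (both C4 epimers), via lithium propiolate acetylide 20 (not isolated)
Conditions: 13, LiN(SiMe3)2, THF, −78 °C; 19, −78 °C; AcOH
Reagents that add atoms: lithium hexamethyldisilazide C[Si](C)(C)N([Li])[Si](C)(C)C (its lithium stays only in 20)
Why: 1,2-addition of a lithium propiolate to an aldehyde forms the C3–C4 bond at −78 °C, and no facial selectivity is needed because both C4 epimers are carried into the same ynone.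

Step 12
Reactants: 21 open-chain 4-hydroxy-2-ynoate (both C4 epimers)
Product: 22 open-chain 4-oxo-2-ynoate
Conditions: Dess–Martin periodinane, CH2Cl2, 0 °C
Reagents that add atoms: none
Why: Dess–Martin oxidation merges the two C4 epimers into one ynone, the oxirane C5–H being too weakly acidic to epimerise.

Step 13
Reactants: 22 open-chain 4-oxo-2-ynoate
Product: 23 open-chain (4R)-4-hydroxy-2-ynoate
Conditions: (S)-Alpine-Borane [B-isopinocampheyl-9-BBN from (−)-α-pinene], THF, 0 °C to rt; MeOH
Reagents that add atoms: none
Why: Midland reduction, in which hydride passes from the pinanyl group through a boat-like six-membered transition state with the slim alkynyl group next to the pinanyl methyl, so that the reagent from (−)-α-pinene should give the (4R)-alcohol under reagent control, and activated 4-oxo-2-ynoates should react fast enough that the vinyl groups meet no free 9-BBN.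

Step 14
Reactants: 23 open-chain (4R)-4-hydroxy-2-ynoate
Product: 24 open-chain tris-TBS ynoate diene
Conditions: TBSOTf, 2,6-lutidine, CH2Cl2, −78 °C
Reagents that add atoms: tert-butyldimethylsilyl triflate CC(C)(C)[Si](C)(C)OS(=O)(=O)C(F)(F)F
Why: Silylation with a non-nucleophilic base blocks the C4 hydroxyl, which would otherwise attack C1 once C2–C3 has become a Z-alkene.

Step 15
Reactants: 24 open-chain tris-TBS ynoate diene
Product: 25 hexacarbonyldicobalt complex of 24
Conditions: Co2(CO)8, CH2Cl2, rt
Reagents that add atoms: dicobalt octacarbonyl O=C=[Co](=C=O)(=C=O)(=C=O)[Co](=C=O)(=C=O)(=C=O)=C=O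
Why: Alkyne complexation, in which Co2(CO)8 loses two CO and binds only the triple bond, gives the C2Co2 tetrahedrane that masks and bends the ynoate while alkenes, oxirane, ester and silyl ethers stay untouched.

Step 16
Reactants: 25 hexacarbonyldicobalt complex of 24
Product: 27 saturated 20-membered lactone cobalt complex, via macrocyclic C12=C13 alkene complex 26 (not isolated)
Conditions: RuCl2(=CHPh)(PCy3)(H2IMes) (second-generation Grubbs catalyst, 15 mol %), CH2Cl2 (0.5 mM), reflux, argon sparge; concentrated to about 0.05 M; 2-nitrobenzenesulfonohydrazide (excess, in portions), Et3N, rt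
Reagents that add atoms: none
Why: Ring-closing olefin metathesis followed in the same flask by diimide transfer hydrogenation: the ruthenium alkylidene loads onto one terminal vinyl group, a [2+2] cycloaddition/cycloreversion with the other vinyl group forms C12=C13 with loss of ethene, and HN=NH released from the sulfonohydrazide then adds H2 in a concerted syn fashion. The closest known reaction types are the metathesis macrocyclisation of ester-tethered dienes that carry an alkyne–Co2(CO)6 unit and the diimide saturation of alkenes next to such clusters. The one ring closed is the 20-membered lactone ring, by end-to-end union of two monosubstituted alkenes at high dilution, helped by the roughly 140° bend at C2 and C3 in the tetrahedrane, which folds the chain as the later Z-alkene does. No stereocentre is formed, and the E/Z mixture 26 is funnelled into the single saturated compound 27. The step needs chemoselectivity for the two vinyl groups and then for C12=C13 over C2–C3, and this is secured because the only other π system is locked in the coordinatively saturated cluster, so that neither enyne metathesis nor alkyne reduction can compete. Ring against oligomer is handled by dilution and removal of ethene, since oligomers stay metathesis-active and can back-bite to the ring.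

Step 17
Reactants: 27 saturated 20-membered lactone cobalt complex
Product: 28 20-membered tris-TBS ring ynoate
Conditions: N-methylmorpholine N-oxide (excess), CH2Cl2, rt
Reagents that add atoms: none
Why: Oxidative decomplexation, in which the amine N-oxide oxidises CO ligands to CO2 so that the cluster falls apart, releases the free ynoate under neutral conditions that spare oxirane and silyl ethers.

Step 18
Reactants: 28 20-membered tris-TBS ring ynoate
Product: 29 tris-TBS (2Z)-macrolide
Conditions: H2 (1 atm), Pd/CaCO3 poisoned with Pb(OAc)2, quinoline, EtOAc, rt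
Reagents that add atoms: none
Why: Lindlar semihydrogenation delivers H2 syn on the poisoned palladium surface to the only remaining π bond and so gives the Z-enoate, with quinoline holding back over-reduction.

Step 19
Reactants: 29 tris-TBS (2Z)-macrolide
Product: 30 target macrolide CNP0461152.1
Conditions: HF·pyridine, pyridine, THF, 0 °C to rt
Reagents that add atoms: none
Why: Fluoride-mediated desilylation under buffered, weakly acidic conditions frees the three hydroxyl groups without forming an alkoxide, so that neither attack of O4 on C1 nor epoxide migration should set in.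

Compound list
1 | methyl (R)-3-hydroxybutanoate | C[C@@H](O)CC(=O)OC | starting material
2 | tert-butyl acetate | CC(=O)OC(C)(C)C | starting material
3 | lithium enolate of tert-butyl acetate | C=C(O[Li])OC(C)(C)C | intermediate
4 | tert-butyl (5R)-5-hydroxy-3-oxohexanoate | C[C@@H](O)CC(=O)CC(=O)OC(C)(C)C | intermediate
5 | tert-butyl (3R,5R)-3,5-dihydroxyhexanoate (syn-diol) | C[C@@H](O)C[C@@H](O)CC(=O)OC(C)(C)C | intermediate
6 | tert-butyl (3R,5R)-3,5-bis(tert-butyldimethylsilyloxy)hexanoate | C[C@@H](O[Si](C)(C)C(C)(C)C)C[C@@H](O[Si](C)(C)C(C)(C)C)CC(=O)OC(C)(C)C | intermediate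
7 | (3R,5R)-3,5-bis(tert-butyldimethylsilyloxy)hexanal | C[C@@H](O[Si](C)(C)C(C)(C)C)C[C@@H](O[Si](C)(C)C(C)(C)C)CC=O | intermediate
8 | 7-bromohept-1-ene | C=CCCCCCBr | starting material
9 | hept-6-enylmagnesium bromide | C=CCCCCC[Mg]Br | intermediate
10 | di(hept-6-enyl)zinc | C=CCCCCC[Zn]CCCCCC=C | intermediate
11 | (2R,4S,6S)-2,4-bis(tert-butyldimethylsilyloxy)tridec-12-en-6-ol (all-syn, C13–C24 part plus one vinyl carbon) | C[C@@H](O[Si](C)(C)C(C)(C)C)C[C@@H](O[Si](C)(C)C(C)(C)C)C[C@@H](O)CCCCCC=C | intermediate
12 | propiolic acid | C#CC(=O)O | starting material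
13 | (2R,4S,6S)-2,4-bis(tert-butyldimethylsilyloxy)tridec-12-en-6-yl prop-2-ynoate | C[C@@H](O[Si](C)(C)C(C)(C)C)C[C@@H](O[Si](C)(C)C(C)(C)C)C[C@H](CCCCCC=C)OC(=O)C#C | intermediate
14 | prop-2-yn-1-ol | C#CCO | starting material
15 | dilithium salt of prop-2-yn-1-ol | [Li]C#CCO[Li] | intermediate
16 | dec-9-en-2-yn-1-ol | C=CCCCCCC#CCO | intermediate
17 | (2E)-deca-2,9-dien-1-ol | C=CCCCCC/C=C/CO | intermediate
18 | [(2S,3S)-3-(hept-6-en-1-yl)oxiran-2-yl]methanol | C=CCCCCC[C@@H]1O[C@H]1CO | intermediate
19 | (2R,3S)-3-(hept-6-en-1-yl)oxirane-2-carbaldehyde | C=CCCCCC[C@@H]1O[C@H]1C=O | intermediate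
20 | lithium acetylide of propiolate 13 | C[C@@H](O[Si](C)(C)C(C)(C)C)C[C@@H](O[Si](C)(C)C(C)(C)C)C[C@H](CCCCCC=C)OC(=O)C#C[Li] | intermediate
21 | open-chain 4-hydroxy-2-ynoate, both C4 epimers, other five stereocentres spatially as in 30 | C[C@@H](O[Si](C)(C)C(C)(C)C)C[C@@H](O[Si](C)(C)C(C)(C)C)C[C@H](CCCCCC=C)OC(=O)C#CC(O)[C@H]1[C@H](CCCCCC=C)O1 | intermediate
22 | open-chain 4-oxo-2-ynoate (epoxy ynone) | C[C@@H](O[Si](C)(C)C(C)(C)C)C[C@@H](O[Si](C)(C)C(C)(C)C)C[C@H](CCCCCC=C)OC(=O)C#CC(=O)[C@H]1[C@H](CCCCCC=C)O1 | intermediate
23 | open-chain (4R)-4-hydroxy-2-ynoate, all six stereocentres spatially as in 30 | C[C@@H](O[Si](C)(C)C(C)(C)C)C[C@@H](O[Si](C)(C)C(C)(C)C)C[C@H](CCCCCC=C)OC(=O)C#C[C@H]([C@H]1[C@H](CCCCCC=C)O1)O | intermediate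
24 | open-chain tris-TBS ynoate diene (C4 silyl ether of 23) | C[C@@H](O[Si](C)(C)C(C)(C)C)C[C@@H](O[Si](C)(C)C(C)(C)C)C[C@H](CCCCCC=C)OC(=O)C#C[C@H]([C@H]1[C@H](CCCCCC=C)O1)O[Si](C)(C)C(C)(C)C | intermediate
25 | hexacarbonyldicobalt complex of 24 (C2 and C3 in a C2Co2 tetrahedrane) | C[C@@H](O[Si](C)(C)C(C)(C)C)C[C@@H](O[Si](C)(C)C(C)(C)C)C[C@H](CCCCCC=C)OC(=O)C12C3([Co]1(=C=O)(=C=O)(=C=O)[Co]23(=C=O)(=C=O)=C=O)[C@H]([C@H]4[C@H](CCCCCC=C)O4)O[Si](C)(C)C(C)(C)C | intermediate
26 | 20-membered lactone cobalt complex with C12=C13 double bond (E/Z mixture) | C[C@@H](O[Si](C)(C)C(C)(C)C)C[C@@H](O[Si](C)(C)C(C)(C)C)C[C@@H]1CCCCCC=CCCCCC[C@@H]2O[C@H]2[C@H](O[Si](C)(C)C(C)(C)C)C34C5(C(=O)O1)[Co]3(=C=O)(=C=O)(=C=O)[Co]45(=C=O)(=C=O)=C=O | intermediate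
27 | saturated 20-membered lactone cobalt complex | C[C@@H](O[Si](C)(C)C(C)(C)C)C[C@@H](O[Si](C)(C)C(C)(C)C)C[C@@H]1CCCCCCCCCCCC[C@@H]2O[C@H]2[C@H](O[Si](C)(C)C(C)(C)C)C34C5(C(=O)O1)[Co]3(=C=O)(=C=O)(=C=O)[Co]45(=C=O)(=C=O)=C=O | intermediate
28 | 20-membered tris-TBS ring ynoate | C[C@@H](O[Si](C)(C)C(C)(C)C)C[C@@H](O[Si](C)(C)C(C)(C)C)C[C@@H]1CCCCCCCCCCCC[C@@H]2O[C@H]2[C@H](O[Si](C)(C)C(C)(C)C)C#CC(=O)O1 | intermediate
29 | tris-TBS (2Z)-macrolide, stereocentres spatially as in 30 | C[C@@H](O[Si](C)(C)C(C)(C)C)C[C@@H](O[Si](C)(C)C(C)(C)C)C[C@@H]1CCCCCCCCCCCC[C@@H]2O[C@H]2[C@H](O[Si](C)(C)C(C)(C)C)/C=C\C(=O)O1 | intermediate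
30 | CNP0461152.1, (2Z,4R,5S,6S,19S)-5,6-epoxy-4-hydroxy-19-[(2R,4R)-2,4-dihydroxypentyl]nonadec-2-en-19-olide | C[C@@H](O)C[C@@H](O)C[C@@H]1CCCCCCCCCCCC[C@@H]2O[C@H]2[C@H](O)/C=C\C(=O)O1 | target

Total step count: 19. Longest linear sequence: 15 steps (steps 1–6 and 11–19). The epoxy aldehyde branch (steps 7–10) joins at step 11.

Steps most likely to fail

First, step 16. Loss of CO from the cluster may poison the ruthenium carbene. Slow closure may then give way to oligomerisation or to alkene migration before the ring forms, and the diimide stage may erode the cluster. The fallback leaves cobalt out. It sets out from 24 and comes back at 29, skipping steps 15 to 18.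
- Compound 24 is semihydrogenated (H2, Pd/CaCO3 poisoned with Pb(OAc)2, quinoline, stopped after one equivalent) to the open-chain Z-enoate triene F1. Its electron-poor C2=C3 bond, flanked by the C4 silyl ether, should not take part in metathesis.
- Ring-closing metathesis with the same ruthenium catalyst at high dilution gives the macrocyclic C12=C13 diene F2.
- Hydrogenation with RhCl(PPh3)3 under H2 in benzene should saturate the unhindered isolated alkene in preference to the shielded conjugated one and give 29.

Second, step 13. Slow hydride transfer to the α-branched ketone would let the reagent dissociate into α-pinene and 9-BBN. That would bring unselective reduction and hydroboration of the vinyl groups, and the bias of the neighbouring oxirane may erode facial selectivity. The fallback sets C4 during bond formation instead of by reduction. It sets out from 13 and 19 and comes back at 23, skipping steps 11 to 13. Propiolate 13 is zincated with Et2Zn and added to 19 under a BINOL/Ti(OiPr)4 catalyst, a catalytic asymmetric alkynylation of aldehydes. The BINOL enantiomer is chosen for attack on the Re face of the aldehyde. This fallback makes no compound outside the list (F0).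

Third, step 19. Once O4 is free next to the Z-enoate, acyl transfer to a five-membered lactone with rupture of the large ring may set in during the long acidic fluoride treatment, along with opening of the oxirane. The fallback swaps the order of the last operations. It sets out from 28 and comes back at 30. The silyl groups are removed with HF·pyridine at the alkyne stage to give the ring ynoate triol F3, in which the linear C2≡C3 unit keeps O4 away from C1. The neutral semihydrogenation (H2, Pd/CaCO3 poisoned with Pb(OAc)2, quinoline) then becomes the last step and gives 30 directly.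

Further compounds
F1 | step 16 | open-chain tris-TBS (2Z)-enoate triene | C[C@@H](O[Si](C)(C)C(C)(C)C)C[C@@H](O[Si](C)(C)C(C)(C)C)C[C@H](CCCCCC=C)OC(=O)/C=C\[C@H]([C@H]1[C@H](CCCCCC=C)O1)O[Si](C)(C)C(C)(C)C
F2 | step 16 | tris-TBS (2Z)-macrolide with C12=C13 double bond (E/Z mixture) | C[C@@H](O[Si](C)(C)C(C)(C)C)C[C@@H](O[Si](C)(C)C(C)(C)C)C[C@@H]1CCCCCC=CCCCCC[C@@H]2O[C@H]2[C@H](O[Si](C)(C)C(C)(C)C)/C=C\C(=O)O1
F0 | step 13 | none | none
F3 | step 19 | 20-membered ring ynoate triol | C[C@@H](O)C[C@@H](O)C[C@@H]1CCCCCCCCCCCC[C@@H]2O[C@H]2[C@H](O)C#CC(=O)O1
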